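The neighbouring flask took its starting material in one portion; this row feeds it over the run instead, at rising strength.

    starting material + free catalyst ⇌ catalyst intermediate A (K1 = 14 /M, k1 = 1.8 /M/min)
    catalyst intermediate A → free catalyst + target (k2 = 0.23 /min)
    second substrate + free catalyst ⇌ catalyst intermediate B (K3 = 2.8 /M, k3 = 0.10 /M/min)
    catalyst intermediate B → free catalyst + second product (k4 = 0.11 /min)
    target ⇌ isomer of the product (K5 = 1.9, k5 = 4.2 × 10⁻⁵ /min)
    2 second substrate → homo dimer (k6 = 1.2 × 10⁻⁴ /M/min)
    free catalyst + added ligand ⇌ idle complex (K7 = 26 /M, k7 = 0.014 /M/min)

all flasks: second substrate 0.240 M; free catalyst 4.4 mM; added ligand 22 mM; time 2.5 d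

| charge | starting material |
|---|---|
| ochre | 0.0040 M (fed, over 2.5 d) |
| green | 0.012 M (fed, over 2.5 d) |
| blue | 0.040 M (fed, over 2.5 d) |
| teal | 0.12 M (fed, over 2.5 d) |

* share of target in all that became target or isomer of the product for ochre, green, blue, teal, in this order
* the course of these numbers from the first flask to the last (hardly changes / rises all the way / rises, then falls / falls all the way / falls, then rises)

- where a step has two of a species, its rate is k times that concentration squared, and two are used at each turn
- "hardly changes" means that all values lie within two and a half points (for a concentration: within two and a half percent of the largest)
- run time (ochre): 2.5 d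

**The clock.** Isomer grows with the time product has stood, so reckon that time. The sum of target and isomer leaves zero with zero slope, since the flask starts without starting material. Fed starting material then builds a pool, used up pseudo-first-order. Catalyst intermediate A goes on to target in a share 64.1 % of its visits, so the hold-up is one over that share times step 1's forward rate constant and free catalyst. With the catalyst charge taken as free, the hold-up is 197 min.

**Second pass.** Put that back: the catalyst is not free. Idle complex comes to balance with a half-time of 819 min, shorter than the feed, at 0.57 per free catalyst. Catalyst intermediate B stands at 0.165 per free catalyst, from the starting charges. So the free share is 57.6 %, and the hold-up becomes 342 min.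

**Knee, level.** Past that knee the sum climbs parallel to the feed, behind it by a pool of 9.50 % of the charge. Product made along this line has an average standing time of 1630 min at the end of the feed. Call this the mean product age. Target relaxes towards an isomer share of 65.5 % with the rate constant 6.41 × 10⁻⁵ /min, so the isomer share is 6.50 % and the target share 93.5 %.

**The charge.** In teal the pool binds 5.72 % as much catalyst as stands free, and that lengthens the hold-up by 11.3 min, so it shortens the age by 5.63 min. Commit to 93.5 % along the row, flat.

**Forecast.** It gave 93.5 %, 93.5 %, 93.5 % and 93.6 %, course hardly changes, on the ground that near-linear catalysis “cancels the charge from the share”.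

**Result.** The flasks give 93.4 %, 93.4 %, 93.4 % and 93.4 %: hardly changes.

**Second flask.** Read the age from ochre: 8.4 % of the charge still stood as starting material, so the age is 1650 min and the share 93.4 %. The feed over time and the reading at 2.5 d act together to hold teal there: read ten times later, teal shows 42.0 %. Charged at once, teal's product has the feed time less the hold-up as its age, 3290 min, twice ochre's, which reckons to 87.6 %. That run, below the forecast's 93.6 %, reads 87.5 %.

The constants belong to no real substance; no experiment stands behind them.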